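**Plan**

1. Locants: C1 (CO2H), C2, C3 (ring carbon with CH3), C4 (ring CH2), C5 (ring carbon with CH3), C6–C15 (side chain, CH3 on C7 and C11, phenyl on C15). Retrosynthetic cuts, in order: CO2H back to CH2OH at C1; the C5–CH3 bond; the O–C3 ring bond (the peroxide then sits on C5 as a hydroperoxy ketal); C5–C6; C8–C9 and C14=C15 in the side chain.
2. Enabling feature: C3 is a fully substituted carbon carrying CH3, the ring oxygen and a two-carbon arm that ends at C1. With C1 at the alcohol level, O–C3 and O–C1 can be one oxetane ring (absent from the target). C1–C5 plus the C3 methyl is then the skeleton of (R)-mevalonolactone, and C5 can wait at the ketone level.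
3. Forward: side-chain bromide 9 (C6–C15) by copper-catalysed sp3–sp3 coupling, cross-metathesis and hydrogenation; oxetane Weinreb amide 13 from mevalonolactone; union at C5–C6 to ketone 15; methylenation to 16.
4. Rings: ozonolysis in methanol puts a hydroperoxy ketal on C5, and its OOH opens the oxetane at C3 to close the dioxolane. The freed C1 alcohol ties back onto C5 as a second temporary ring (the oxane of a 2,6,7-trioxabicyclo[3.2.1]octane, 19). MeTiCl3 cuts this bridge while installing the C5 methyl; oxidation at C1 gives the acid.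
5. Stereochemistry: C7 and C11 from (S)-3-bromo-2-methylpropan-1-ol and (S)-citronellyl bromide; C3 from (R)-mevalonolactone with SN2-type inversion in the oxetane opening; C5 from the bicyclic ketal, methyl entering anti to the bridge and therefore cis to the C3 methyl.

Key step: step 11

Remark: compounds 1, 3, 6 and 10 are taken as commercial (1, 3 and 10 in high enantiomeric purity); CIP descriptors change along the route where only priorities change, so the SMILES strings define the configurations.

**Route**

Step 1
Reactants: 1 (2S)-3-bromo-2-methylpropan-1-ol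
Product: 2 {[(2S)-3-bromo-2-methylpropoxy]methyl}benzene
Conditions: BnOC(=NH)CCl3 (1.3 equiv), TfOH (5 mol%), CH2Cl2/cyclohexane, 0 °C to rt
Reagents that add atoms: benzyl 2,2,2-trichloroacetimidate, N=C(OCc1ccccc1)C(Cl)(Cl)Cl
Why: Acid-catalysed O-benzylation with the trichloroacetimidate avoids base, which would close the bromo alkoxide to an oxetane, and leaves the stereocentre untouched.

Step 2
Reactants: 2 {[(2S)-3-bromo-2-methylpropoxy]methyl}benzene; 3 (6S)-8-bromo-2,6-dimethyloct-2-ene [(S)-citronellyl bromide]
Product: 5 ({[(2R,6R)-2,6,10-trimethylundec-9-en-1-yl]oxy}methyl)benzene, via Grignard reagent 4 (not isolated)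
Conditions: 2, Mg, THF, 40 °C; then 3, Li2CuCl4 (3 mol%), THF, −20 °C to rt
Reagents that add atoms: none
Why: Copper-catalysed coupling of a primary Grignard reagent with a primary alkyl bromide (Kochi-type sp3–sp3 coupling) should join C8 to C9 without touching either methyl-bearing stereocentre.

Step 3
Reactants: 5 ({[(2R,6R)-2,6,10-trimethylundec-9-en-1-yl]oxy}methyl)benzene; 6 styrene
Product: 7 ({[(2R,6R,9E)-2,6-dimethyl-10-phenyldec-9-en-1-yl]oxy}methyl)benzene
Conditions: 6 (5 equiv), (H2IMes)(PCy3)Cl2Ru=CHPh (second-generation Grubbs catalyst, 5 mol%), CH2Cl2, 40 °C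
Reagents that add atoms: none
Why: Olefin cross-metathesis of the prenyl-type trisubstituted alkene with styrene should exchange the isopropylidene end for a benzylidene end with loss of 2-methylpropene, forming the C14=C15 bond.

Step 4
Reactants: 7 ({[(2R,6R,9E)-2,6-dimethyl-10-phenyldec-9-en-1-yl]oxy}methyl)benzene
Product: 8 (2R,6S)-2,6-dimethyl-10-phenyldecan-1-ol
Conditions: H2 (1 atm), Pd/C (10%), EtOH, rt
Reagents that add atoms: none
Why: Heterogeneous hydrogenation should saturate the styrenyl double bond and hydrogenolyse the benzyl ether in one operation, with no stereocentre involved.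

Step 5
Reactants: 8 (2R,6S)-2,6-dimethyl-10-phenyldecan-1-ol
Product: 9 [(5S,9R)-10-bromo-5,9-dimethyldecyl]benzene
Conditions: CBr4, PPh3, CH2Cl2, 0 °C
Reagents that add atoms: carbon tetrabromide, BrC(Br)(Br)Br
Why: Appel bromination converts the primary alcohol to the bromide under neutral conditions and does not touch the neighbouring stereocentre.

Step 6
Reactants: 10 (4R)-4-hydroxy-4-methyloxan-2-one [(R)-mevalonolactone]
Product: 11 (3R)-3,5-dihydroxy-N-methoxy-N,3-dimethylpentanamide
Conditions: MeNH(OMe)·HCl (2 equiv), i-PrMgCl (5 equiv), THF, −20 to 0 °C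
Reagents that add atoms: N,O-dimethylhydroxylamine hydrochloride, CNOC.Cl
Why: Magnesium-amide aminolysis of the lactone (Weinreb amide formation) opens the ring and keeps the two arms of the tertiary carbinol different, with its configuration retained.

Step 7
Reactants: 11 (3R)-3,5-dihydroxy-N-methoxy-N,3-dimethylpentanamide
Product: 12 (3R)-3-hydroxy-5-[methoxy(methyl)amino]-3-methyl-5-oxopentyl 4-methylbenzenesulfonate
Conditions: TsCl (1.05 equiv), Et3N, DMAP (5 mol%), CH2Cl2, 0 °C
Reagents that add atoms: 4-methylbenzenesulfonyl chloride, Cc1ccc(cc1)S(Cl)(=O)=O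
Why: The primary hydroxyl is sulfonylated selectively in the presence of the hindered tertiary one.

Step 8
Reactants: 12 (3R)-3-hydroxy-5-[methoxy(methyl)amino]-3-methyl-5-oxopentyl 4-methylbenzenesulfonate
Product: 13 N-methoxy-N-methyl-2-[(2R)-2-methyloxetan-2-yl]acetamide
Conditions: KOt-Bu (1.1 equiv), THF, 0 °C to rt
Reagents that add atoms: none
Why: Intramolecular Williamson etherification (4-exo-tet) of the tertiary alkoxide onto the primary tosylate closes the oxetane with retention at the carbinol carbon, helped by the geminal disubstitution.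

Step 9
Reactants: 9 [(5S,9R)-10-bromo-5,9-dimethyldecyl]benzene; 13 N-methoxy-N-methyl-2-[(2R)-2-methyloxetan-2-yl]acetamide
Product: 15 (4R,8S)-4,8-dimethyl-1-[(2R)-2-methyloxetan-2-yl]-12-phenyldodecan-2-one, via Grignard reagent 14 (not isolated)
Conditions: 9, Mg, THF, 45 °C; then 13, THF, −10 °C; pH 7 phosphate buffer
Reagents that add atoms: none
Why: Weinreb ketone synthesis stops at single addition through the chelated tetrahedral adduct and gives the ketone that holds C5 at the carbonyl oxidation level.

Step 10
Reactants: 15 (4R,8S)-4,8-dimethyl-1-[(2R)-2-methyloxetan-2-yl]-12-phenyldodecan-2-one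
Product: 16 (2S)-2-[(4R,8S)-4,8-dimethyl-2-methylidene-12-phenyldodecyl]-2-methyloxetane
Conditions: Cp2TiMe2 (2.5 equiv), toluene/THF, 65 °C, dark
Reagents that add atoms: dimethyltitanocene, C[Ti](C)(C1C=CC=C1)C1C=CC=C1
Why: Petasis methylenation is non-basic, so it should give the 1,1-disubstituted alkene (the neutral precursor of the ketone O-oxide needed in step 11) without enolisation-triggered opening of the beta-oxetane.

Step 11
Reactants: 16 (2S)-2-[(4R,8S)-4,8-dimethyl-2-methylidene-12-phenyldodecyl]-2-methyloxetane
Product: 19 (1S,5S)-1-[(2R,6S)-2,6-dimethyl-10-phenyldecyl]-5-methyl-2,6,7-trioxabicyclo[3.2.1]octane, via hydroperoxy ketal 17 (not isolated), via methoxydioxolane alcohol 18 (not isolated)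
Conditions: O3, CH2Cl2/MeOH (4:1), −78 °C; N2 purge, evaporate cold; then TMSOTf (10 mol%), 4 Å MS, CH2Cl2, −78 to 0 °C
Reagents that add atoms: ozone, [O-][O+]=O; methanol, CO (its methoxy group is carried only by 17 and 18)
Why: Ozone cleaves the 1,1-disubstituted alkene so that the more substituted end becomes the ketone O-oxide, which methanol traps as hydroperoxy ketal 17 with loss of formaldehyde. TMSOTf then activates the oxetane oxygen and the terminal oxygen of the OOH group attacks the tertiary oxetane carbon from the rear in a 5-exo-tet closure; this forms the O–C bond at the ring carbon that carries CH3 and the two-carbon arm and closes the 1,2-dioxolane (18). The closest known reaction type is the acid-promoted 5-exo opening of 2,2-disubstituted oxetanes by hydroperoxides and hydroperoxy acetals, which runs with inversion, so the new dioxolane stereocentre is set by the (R)-carbinol centre of mevalonolactone. The primary alcohol set free then displaces methanol at the peroxyketal carbon through the dioxolanyl (peroxycarbenium) cation in a 6-exo-trig closure of the oxane ring; because the three-atom bridge can span the dioxolane on one face only, both epimers of 18 should converge on the single bicycle 19. The step needs the hydroperoxide, not methanol or triflate, to open the oxetane, and needs attack at the tertiary and not the primary oxetane carbon: the five-membered transition state, the better cation-stabilising quaternary carbon, removal of methanol before the acid is added and the low temperature should secure both.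

Step 12
Reactants: 19 (1S,5S)-1-[(2R,6S)-2,6-dimethyl-10-phenyldecyl]-5-methyl-2,6,7-trioxabicyclo[3.2.1]octane
Product: 20 2-[(3S,5R)-5-[(2R,6S)-2,6-dimethyl-10-phenyldecyl]-3,5-dimethyl-1,2-dioxolan-3-yl]ethan-1-ol
Conditions: Me2Zn (3 equiv) and TiCl4 (3 equiv) premixed, CH2Cl2, −78 °C; then 19, −78 to −40 °C; aq. NaHCO3
Reagents that add atoms: dimethylzinc, C[Zn]C
Why: Proposed new method: TiCl4 is known to ionise 3-alkoxy-1,2-dioxolanes at the exocyclic ether C–O bond to dioxolan-3-yl (peroxycarbenium) cations that allylsilanes and silyl ketene acetals trap, and MeTiCl3 (from Me2Zn and TiCl4) is known to methylate ketals and to open cyclic acetals with inversion; in 19 the ether oxygen O2 (bicycle numbering) should be the more basic site, so the C1–O2 bond ionises and methyl should add to the cation on the face opposite the departing titanium-bound oxyethyl bridge, which is also the face away from the larger substituent on the other ring carbon, placing the new CH3 cis to the existing ring methyl and setting the (5R) centre.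

Step 13
Reactants: 20 2-[(3S,5R)-5-[(2R,6S)-2,6-dimethyl-10-phenyldecyl]-3,5-dimethyl-1,2-dioxolan-3-yl]ethan-1-ol
Product: 21 2-[(3R,5R)-5-[(2R,6S)-2,6-dimethyl-10-phenyldecyl]-3,5-dimethyl-1,2-dioxolan-3-yl]acetic acid
Conditions: TEMPO (20 mol%), PhI(OAc)2 (2.5 equiv), MeCN/H2O (1:1), rt
Reagents that add atoms: water, O
Why: Oxoammonium-mediated oxidation of the primary alcohol through the aldehyde hydrate to the acid runs at slightly acidic pH, which should leave the dialkyl peroxide intact and avoid base-induced beta-elimination of the peroxide from the intermediate aldehyde.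

**Compound list**

1 | (2S)-3-bromo-2-methylpropan-1-ol | OC[C@H](C)CBr | starting material
2 | {[(2S)-3-bromo-2-methylpropoxy]methyl}benzene | BrC[C@@H](C)COCc1ccccc1 | intermediate
3 | (6S)-8-bromo-2,6-dimethyloct-2-ene [(S)-citronellyl bromide] | BrCC[C@@H](C)CCC=C(C)C | starting material
4 | [(2S)-3-(benzyloxy)-2-methylpropyl]magnesium bromide | Br[Mg]C[C@@H](C)COCc1ccccc1 | intermediate
5 | ({[(2R,6R)-2,6,10-trimethylundec-9-en-1-yl]oxy}methyl)benzene | C(c1ccccc1)OC[C@H](C)CCC[C@@H](C)CCC=C(C)C | intermediate
6 | styrene | C=Cc1ccccc1 | starting material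
7 | ({[(2R,6R,9E)-2,6-dimethyl-10-phenyldec-9-en-1-yl]oxy}methyl)benzene | C(c1ccccc1)OC[C@H](C)CCC[C@@H](C)CC/C=C/c1ccccc1 | intermediate
8 | (2R,6S)-2,6-dimethyl-10-phenyldecan-1-ol | OC[C@H](C)CCC[C@@H](C)CCCCc1ccccc1 | intermediate
9 | [(5S,9R)-10-bromo-5,9-dimethyldecyl]benzene | BrC[C@H](C)CCC[C@@H](C)CCCCc1ccccc1 | intermediate
10 | (4R)-4-hydroxy-4-methyloxan-2-one [(R)-mevalonolactone] | C[C@@]1(O)CCOC(=O)C1 | starting material
11 | (3R)-3,5-dihydroxy-N-methoxy-N,3-dimethylpentanamide | CON(C)C(=O)C[C@](C)(O)CCO | intermediate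
12 | (3R)-3-hydroxy-5-[methoxy(methyl)amino]-3-methyl-5-oxopentyl 4-methylbenzenesulfonate | CON(C)C(=O)C[C@](C)(O)CCOS(=O)(=O)c1ccc(C)cc1 | intermediate
13 | N-methoxy-N-methyl-2-[(2R)-2-methyloxetan-2-yl]acetamide | CON(C)C(=O)C[C@@]1(C)CCO1 | intermediate
14 | [(2R,6S)-2,6-dimethyl-10-phenyldecyl]magnesium bromide | Br[Mg]C[C@H](C)CCC[C@@H](C)CCCCc1ccccc1 | intermediate
15 | (4R,8S)-4,8-dimethyl-1-[(2R)-2-methyloxetan-2-yl]-12-phenyldodecan-2-one | C[C@@H](CCCCc1ccccc1)CCC[C@@H](C)CC(=O)C[C@@]2(C)CCO2 | intermediate
16 | (2S)-2-[(4R,8S)-4,8-dimethyl-2-methylidene-12-phenyldodecyl]-2-methyloxetane | C[C@@H](CCCCc1ccccc1)CCC[C@@H](C)CC(=C)C[C@@]2(C)CCO2 | intermediate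
17 | (2R)-2-[(4R,8S)-2-hydroperoxy-2-methoxy-4,8-dimethyl-12-phenyldodecyl]-2-methyloxetane (both epimers at the ketal carbon) | C[C@@H](CCCCc1ccccc1)CCC[C@@H](C)CC(OC)(OO)C[C@@]2(C)CCO2 | intermediate
18 | 2-[(3S)-5-[(2R,6S)-2,6-dimethyl-10-phenyldecyl]-5-methoxy-3-methyl-1,2-dioxolan-3-yl]ethan-1-ol (both epimers at the ketal carbon) | C[C@@H](CCCCc1ccccc1)CCC[C@@H](C)CC2(OC)C[C@](C)(CCO)OO2 | intermediate
19 | (1S,5S)-1-[(2R,6S)-2,6-dimethyl-10-phenyldecyl]-5-methyl-2,6,7-trioxabicyclo[3.2.1]octane | C[C@@H](CCCCc1ccccc1)CCC[C@@H](C)C[C@]23C[C@](C)(CCO2)OO3 | intermediate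
20 | 2-[(3S,5R)-5-[(2R,6S)-2,6-dimethyl-10-phenyldecyl]-3,5-dimethyl-1,2-dioxolan-3-yl]ethan-1-ol | C[C@@H](CCCCc1ccccc1)CCC[C@@H](C)C[C@]2(C)C[C@](C)(CCO)OO2 | intermediate
21 | 2-[(3R,5R)-5-[(2R,6S)-2,6-dimethyl-10-phenyldecyl]-3,5-dimethyl-1,2-dioxolan-3-yl]acetic acid | C[C@@H](CCCCc1ccccc1)CCC[C@@H](C)C[C@]1(C)C[C@](C)(CC(=O)O)OO1 | target

**Step count and risks**

Total step count: 13. Longest linear sequence: 10 steps (steps 1–5 and 9–13).

Step 12 (proposed new method). The methylation may fail through poor facial selectivity (methyl delivered from a titanium alkoxide on the bridge side), through ionisation of the ketal at the peroxide oxygen instead of the ether oxygen, or through Lewis-acid-induced heterolysis of the O–O bond. The fallback uses known chemistry and sets out from alkene 16. Cobalt-catalysed hydroperoxysilylation (Co(acac)2, O2, Et3SiH, 1,2-dichloroethane; Mukaiyama–Isayama peroxidation) should give triethyl({(4R,8S)-2,4,8-trimethyl-1-[(2R)-2-methyloxetan-2-yl]-12-phenyldodecan-2-yl}peroxy)silane F1 as both epimers at the new peroxide carbon. TMSOTf in CH2Cl2 should then trigger the same 5-exo opening of the oxetane with loss of the silyl group, giving 20 together with its C5 epimer 2-[(3S,5S)-5-[(2R,6S)-2,6-dimethyl-10-phenyldecyl]-3,5-dimethyl-1,2-dioxolan-3-yl]ethan-1-ol F2. Chromatographic separation returns 20 to the route. This path gives up control of C5.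

Step 11. The primary ozonide may fragment toward formaldehyde O-oxide (returning ketone 15), the hydroperoxy ketal may undergo acid-induced Criegee-type rearrangement before it reaches the oxetane, or methanol may open the oxetane in place of the hydroperoxide. The fallback sets out from ketone 15 and inverts the order of the two C–O bond formations. Ethereal H2O2 with TMSOTf (Et2O, −78 to 0 °C) should open the oxetane at its tertiary carbon with inversion, as in the perhydrolysis of 2,2-disubstituted oxetanes, to give (3S,7R,11S)-3-hydroperoxy-1-hydroxy-3,7,11-trimethyl-15-phenylpentadecan-5-one F3. Its hydroperoxide and hydroxyl groups should then close onto the ketone under the same acid with loss of water, giving bicyclic peroxyketal 19, where the route is rejoined.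

Step 3. Metathesis of the trisubstituted alkene may be slow, and catalyst decomposition and styrene self-metathesis may leave the conversion incomplete. The fallback sets out from 5 and replaces metathesis by olefination. Ozonolysis with Me2S work-up (CH2Cl2, −78 °C) should give (4R,8R)-9-(benzyloxy)-4,8-dimethylnonanal F4, and Wittig reaction with benzylidenetriphenylphosphorane (BnPPh3Cl, KOt-Bu, THF, 0 °C) should give 7 accompanied by its Z isomer ({[(2R,6R,9Z)-2,6-dimethyl-10-phenyldec-9-en-1-yl]oxy}methyl)benzene F5. The route is rejoined at 7, since both olefin isomers are hydrogenated to 8 in step 4.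

Further compounds

F1 | step 12 | triethyl({(4R,8S)-2,4,8-trimethyl-1-[(2R)-2-methyloxetan-2-yl]-12-phenyldodecan-2-yl}peroxy)silane (both epimers at the peroxide carbon) | C[C@@H](CCCCc1ccccc1)CCC[C@@H](C)CC(C)(OO[Si](CC)(CC)CC)C[C@@]2(C)CCO2
F2 | step 12 | 2-[(3S,5S)-5-[(2R,6S)-2,6-dimethyl-10-phenyldecyl]-3,5-dimethyl-1,2-dioxolan-3-yl]ethan-1-ol | C[C@@H](CCCCc1ccccc1)CCC[C@@H](C)C[C@@]2(C)C[C@](C)(CCO)OO2
F3 | step 11 | (3S,7R,11S)-3-hydroperoxy-1-hydroxy-3,7,11-trimethyl-15-phenylpentadecan-5-one | C[C@@H](CCCCc1ccccc1)CCC[C@@H](C)CC(=O)C[C@](C)(CCO)OO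
F4 | step 3 | (4R,8R)-9-(benzyloxy)-4,8-dimethylnonanal | C(c1ccccc1)OC[C@H](C)CCC[C@@H](C)CCC=O
F5 | step 3 | ({[(2R,6R,9Z)-2,6-dimethyl-10-phenyldec-9-en-1-yl]oxy}methyl)benzene | C(c1ccccc1)OC[C@H](C)CCC[C@@H](C)CC/C=C\c1ccccc1
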